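**Plan**

1. Retrosynthesis: cut C13–C14 (prenyl from allyl by cross-metathesis), C2–O and C12–C13 first. Then cut C9–C10, the bond that closes the cyclopentene (C8=C9 comes from a C8 ketone made by carbenoid C–H insertion). Then cut C7–C8 and C6–C10 (vinyl conjugate addition and aldol on a cycloheptenone), the C1–O and C5–O bonds (singlet oxygen) and C4–C11 (Michael addition).
2. Forward: the seven-membered ring is bought as cycloheptanone. The side-chain stub enters at C4, oxygen at C1 and C5, then the C7 and C6 arms. A lactone ties C5–O to C12. The five-membered ring is closed last onto this monocycle, trans-fused, and the C1 methylene, side chain, C2 hydroxyl and prenyl group finish the route.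
3. Enabling feature: C10 carries oxygen and lies 1,5 to C9 across the trans C6–C7 bond. In the precursor its tertiary C–H bond, α to a silyl ether, is the best placed and most activated C–H bond for a carbenoid at C9 held by an acyl group on C7.
4. Insertion with retention turns the secondary carbinol at C10 into the quaternary carbinol with CH3 cis to C5, the arrangement that addition of a carbon nucleophile to a C10 ketone would not favour.
5. Stereochemistry: C4 from the chiral Michael catalyst; O at C1 (temporary) and C5 anti to the C4 arm; C7 anti to the C1 silyloxy group; C6 and C10 from a syn-selective titanium aldol; C5 reset by directed reduction; C11 by equilibration in the cis-fused lactone; C10 by retention; C12 by allylborane control; C2 by attack on the less hindered β face.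

Key step: step 15

Numbering used for every compound: C1 bears the exocyclic CH2; C2 is the CH(OH) next to it; C3 is CH2; C4 bears the side chain; C5 is CH(OH); C6 and C7 are the ring-fusion carbons (C6 next to C5); C8=C9; C10 is C(CH3)(OH) on C6. Side chain: C11 (CHCH3), C12 (CHOAc), C13, C14=C15. β is the face of H-7, α the face of H-6.

Assumption: the (R)-binaphthoxide aluminium–lithium catalyst is taken to attack the same enone face of 2 as it does with cyclohex-2-enone, which gives (R) at C4 of 4; if the sense is the opposite, the (S)-binaphthoxide catalyst is used.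

**Route**

Step 1
Reactants: 1 cycloheptanone
Product: 2 cyclohepta-2,6-dien-1-one
Conditions: IBX (2.3 equiv), DMSO, 75 °C
Reagents that add atoms: none
Why: IBX dehydrogenation of a ketone to the enone, applied twice, should stop at the cross-conjugated dienone when the oxidant is limited to just over two equivalents.

Step 2
Reactants: 2 cyclohepta-2,6-dien-1-one, 3 dimethyl methylmalonate
Product: 4 dimethyl 2-methyl-2-[(1R)-3-oxocyclohept-4-en-1-yl]propanedioate
Conditions: AlLi[(R)-binaphthoxide]2 (10 mol %), KOt-Bu (9 mol %), 4 Å MS, THF, rt; 2 in excess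
Reagents that add atoms: none
Why: Catalytic asymmetric Michael addition of a malonate to a cyclic enone, in which the catalyst binds the enone on aluminium and the malonate enolate on the alkali metal so that one face of the β-carbon is attacked, sets C4, while the two enone arms of 2 are equivalent and the second arm is kept for steps 4 to 6.

Step 3
Reactants: 4 malonate adduct
Product: 5 methyl 2-[(1R)-3-oxocyclohept-4-en-1-yl]propanoate (both C11 epimers)
Conditions: LiCl, H2O, DMSO, 150 °C
Reagents that add atoms: none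
Why: Krapcho demethoxycarbonylation removes one ester group, and C11 is left unset because it is equilibrated in the lactone of step 11.

Step 4
Reactants: 5 enone ester
Product: 6 dienyl triflate
Conditions: LiN(i-Pr)2, THF, −78 °C; PhNTf2, −78 → 0 °C
Reagents that add atoms: N-phenylbis(trifluoromethanesulfonimide) O=S(=O)(N(c1ccccc1)S(=O)(=O)C(F)(F)F)C(F)(F)F
Why: Kinetic deprotonation of the enone at the α′ carbon C5 and O-sulfonylation of the cross-conjugated dienolate give the 2-triflyloxy-1,3-diene regiospecifically, the ketone being far more acidic than the ester.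

Step 5
Reactants: 6 dienyl triflate
Product: 7 methyl 2-[(1R)-cyclohepta-2,4-dien-1-yl]propanoate (both C11 epimers)
Conditions: Pd(OAc)2 (5 mol %), PPh3, HCO2H, Bu3N, DMF, 40 °C
Reagents that add atoms: none
Why: Palladium-catalysed formate reduction of the vinyl triflate (oxidative addition to zerovalent palladium, decarboxylation of the formate, C–H reductive elimination) gives the 1,3-diene below the temperature of sigmatropic hydrogen shifts.

Step 6
Reactants: 7 diene
Product: 9 cis-1β,5β-diol (C11 epimers), via endoperoxide 8 (not isolated)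
Conditions: O2, tetraphenylporphyrin (catalytic), visible light, CH2Cl2, 0 °C; then thiourea, MeOH, rt
Reagents that add atoms: dioxygen O=O
Why: [4+2] cycloaddition of singlet oxygen across C5 and C1 of the diene on the face opposite the C4 arm, followed by thiourea cleavage of the O–O bond, puts both hydroxyl groups β, trans to the arm.

Step 7
Reactants: 9 cis-diol
Product: 10 1-O-TBS ether of 9
Conditions: TBSCl (1.05 equiv), imidazole, CH2Cl2, 0 °C
Reagents that add atoms: tert-butyldimethylsilyl chloride CC(C)(C)[Si](C)(C)Cl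
Why: Silylation should select the C1 hydroxyl, which has a CH2 neighbour, over the C5 hydroxyl, which is flanked by the branched C4.

Step 8
Reactants: 10 mono-silyl ether
Product: 11 γ-silyloxy enone (C5 ketone, C6=C7, 1β-OTBS, 4α arm)
Conditions: Dess–Martin periodinane, NaHCO3, CH2Cl2, 0 °C → rt
Reagents that add atoms: none
Why: Oxidation of the allylic C5 alcohol under buffered, non-basic conditions gives the enone without epimerising C4, which is now α to the ketone.

Step 9
Reactants: 11 enone, 12 vinylmagnesium bromide, 13 acetaldehyde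
Product: 14 aldol (7α-vinyl, 6β-[(1R)-1-hydroxyethyl], C5 ketone)
Conditions: 12, CuBr·SMe2 (10 mol %), THF, −78 °C; ClTi(Oi-Pr)3, −78 → −40 °C; 13, −78 °C
Reagents that add atoms: none
Why: Copper-catalysed conjugate addition puts the vinyl group on C7 anti to the γ-silyloxy group at C1, and the derived triisopropoxytitanium enolate adds to acetaldehyde anti to the new C7 substituent with the syn simple selectivity known for such titanium enolates of cyclic ketones, which sets C6 and the (10R) carbinol.

Step 10
Reactants: 14 aldol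
Product: 15 5α,10-diol
Conditions: Me4NBH(OAc)3, AcOH/MeCN, −30 °C
Reagents that add atoms: none
Why: In this Evans–Saksena reduction the acetoxyborohydride bound to the C10 oxygen on the β arm delivers hydride to the β face of the C5 ketone, giving the 1,3-anti diol with the 5α hydroxyl cis to the C4 arm.

Step 11
Reactants: 15 diol ester
Product: 16 cis-fused γ-lactone (O5 to C12, 11S methyl)
Conditions: DBU, PhMe, 80 °C
Reagents that add atoms: none
Why: The 5α hydroxyl and the cis ester arm on C4 close the γ-lactone, and base equilibration of the lactone α-carbon should put the C11 methyl group on the exo face, trans to C3, which is the (11S) configuration of the target.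

Step 12
Reactants: 16 lactone alcohol
Product: 17 10-O-triethylsilyl ether of 16
Conditions: TESCl, imidazole, DMF, rt
Reagents that add atoms: triethylsilyl chloride CC[Si](Cl)(CC)CC
Why: Silylation of the only free hydroxyl gives the ether that activates the C10–H bond for step 15 and prevents oxypalladation in step 13.

Step 13
Reactants: 17 vinyl compound
Product: 18 7α-acetyl compound (C8 methyl ketone)
Conditions: PdCl2 (10 mol %), Cu(OAc)2 (20 mol %), O2 (1 atm), DMA/H2O, rt
Reagents that add atoms: water O
Why: Tsuji–Wacker oxidation of the terminal alkene (Markovnikov hydroxypalladation, then β-hydride elimination) gives the methyl ketone, and the acetate-buffered copper co-oxidant spares the silyl ethers.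

Step 14
Reactants: 18 methyl ketone
Product: 20 α-diazo ketone, via trifluoroacetyl ketone 19 (not isolated)
Conditions: LiN(SiMe3)2, THF, −78 °C; CF3CO2CH2CF3; then MsN3, Et3N, H2O, MeCN, rt
Reagents that add atoms: 2,2,2-trifluoroethyl trifluoroacetate O=C(OCC(F)(F)F)C(F)(F)F; methanesulfonyl azide CS(=O)(=O)N=[N+]=[N-]
Why: In this detrifluoroacetylative diazo transfer the kinetic enolate of the methyl group is trifluoroacetylated and the activated 1,3-diketone takes N2 from the sulfonyl azide with loss of the trifluoroacetyl group, so the diazo group is placed on C9 only.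

Step 15
Reactants: 20 α-diazo ketone
Product: 21 trans-fused cyclopentanone (C8 ketone, 10β-CH3, 10α-OSiEt3)
Conditions: Rh2(OAc)4 (1 mol %), CH2Cl2, 40 °C, slow addition of 20
Reagents that add atoms: none
Why: Rh2(OAc)4 expels N2 from the diazo ketone to give an electrophilic rhodium carbenoid at C9, which inserts into the C10–H bond through a three-centre, hydride-transfer-like transition state that forms the C9–C10 bond as rhodium leaves. The closest known reaction type is the dirhodium-catalysed 1,5 C–H insertion of α-diazo ketones next to an ether oxygen, which gives 3-alkoxycyclopentanones. The cyclopentanone closes in the 1,5 mode and is trans-fused because the arms on C6 and C7 are already trans. C10 is the only new stereocentre and is fixed by retention: the carbenoid carbon takes the place of hydrogen on the (10R) carbinol of step 9, so the methyl group ends β (cis to C5) and the oxygen α. The step needs site selectivity, and the substrate secures it: C10–H is tertiary, α to a silyl ether oxygen and 1,5 to C9, whereas C5–H lies on the opposite ring face and is deactivated by the lactone oxygen, C1–H would give a four-membered ring and C2–H2 is an unactivated methylene. Slow addition keeps the carbenoid from dimerising.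

Step 16
Reactants: 21 cyclopentanone
Product: 22 C8–C9 enol triflate
Conditions: KN(SiMe3)2, THF, −78 °C; N-(5-chloro-2-pyridyl)bis(trifluoromethanesulfonimide), −78 °C
Reagents that add atoms: N-(5-chloro-2-pyridyl)bis(trifluoromethanesulfonimide) O=S(=O)(N(c1ccc(Cl)cn1)S(=O)(=O)C(F)(F)F)C(F)(F)F
Why: Kinetic deprotonation at the C9 methylene, not at the ring-fusion methine C7, and immediate O-triflation at −78 °C should give the enol triflate before the β-silyloxy group on C10 can be expelled.

Step 17
Reactants: 22 enol triflate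
Product: 23 cyclopentene bis-silyl ether (C8=C9)
Conditions: Pd(OAc)2 (5 mol %), PPh3, HCO2H, Bu3N, DMF, 60 °C
Reagents that add atoms: none
Why: Palladium-catalysed formate reduction of the enol triflate gives the C8=C9 alkene of the target.

Step 18
Reactants: 23 bis-silyl ether
Product: 24 1β,10α-diol
Conditions: Bu4NF, THF, 0 °C → rt
Reagents that add atoms: none
Why: Fluoride cleaves both silyl ethers while the lactone keeps O5 and C12 masked.

Step 19
Reactants: 24 diol
Product: 25 C1 ketone
Conditions: Dess–Martin periodinane, NaHCO3, CH2Cl2, 0 °C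
Reagents that add atoms: none
Why: Only the secondary C1 hydroxyl can be oxidised, the C10 hydroxyl being tertiary, and the buffered conditions should leave the β,γ-alkene and C7 untouched.

Step 20
Reactants: 25 ketone
Product: 26 exocyclic alkene (C1=CH2)
Conditions: Tebbe reagent Cp2Ti(μ-Cl)(μ-CH2)AlMe2 (2.5 equiv), pyridine (catalytic), THF/PhMe, −40 → 0 °C
Reagents that add atoms: Tebbe reagent C=[Ti](C1C=CC=C1)C1C=CC=C1.C[Al](C)Cl
Why: Methylenation through the titanium methylidene and an oxatitanacyclobutane is non-basic, so the doubly activated C7–H is not removed, and at low temperature the ketone should react before the lactone.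

Step 21
Reactants: 26 lactone
Product: 27 lactol (both anomers)
Conditions: i-Bu2AlH (2.2 equiv), CH2Cl2, −78 °C
Reagents that add atoms: none
Why: Half-reduction of the γ-lactone stops at the tetrahedral aluminate, which gives the lactol on work-up, one equivalent of hydride being used up by the tertiary hydroxyl.

Step 22
Reactants: 27 lactol
Product: 28 5α,10α,12-triol with the C13–C15 allyl group
Conditions: (−)-Ipc2B(allyl) (3 equiv), Et2O, −78 °C → rt; then NaOH, H2O2
Reagents that add atoms: (−)-B-allyldiisopinocampheylborane C=CCB(C1CC2CC(C1C)C2(C)C)C1CC2CC(C1C)C2(C)C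
Why: Brown allylboration of the open hydroxy-aldehyde form through a chair transition state adds allyl to the si face of C12, which is also the Felkin–Anh face of the α-methyl aldehyde, so reagent and substrate are matched for the (12S) alcohol syn to the C11 methyl group.

Step 23
Reactants: 28 triol
Product: 29 12-acetate
Conditions: Ac2O (1.1 equiv), pyridine, CH2Cl2, 0 °C
Reagents that add atoms: acetic anhydride CC(=O)OC(C)=O
Why: Acylation without a nucleophilic catalyst should take the C12 hydroxyl, because the C5 hydroxyl sits between two branched ring carbons and the C10 hydroxyl is tertiary.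

Step 24
Reactants: 29 acetate
Product: 30 2β-alcohol
Conditions: SeO2 (0.5 equiv), t-BuOOH, CH2Cl2, rt
Reagents that add atoms: selenium dioxide O=[Se]=O; tert-butyl hydroperoxide CC(C)(C)OO
Why: Allylic hydroxylation by the ene reaction of SeO2 at the 1,1-disubstituted alkene and [2,3]-sigmatropic shift should take the ring CH2 at C2 in preference to the CH at C7 and deliver oxygen to the β face, because the α face carries C8 and C11 in 1,3 relationships to C2.

Step 25
Reactants: 30 allyl compound, 31 2-methyl-2-butene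
Product: 32 target
Conditions: second-generation Grubbs catalyst RuCl2(=CHPh)(PCy3)(H2IMes) (5 mol %), 31 as co-solvent, CH2Cl2, 40 °C
Reagents that add atoms: none
Why: Olefin cross-metathesis of the monosubstituted alkene with 2-methyl-2-butene gives the trisubstituted prenyl alkene, while the hindered exocyclic alkene and the cyclopentene next to a quaternary carbon should stay out of the catalytic cycle.

**Compound list**

1 | cycloheptanone | O=C1CCCCCC1 | starting material
2 | cyclohepta-2,6-dien-1-one | O=C1C=CCCC=C1 | intermediate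
3 | dimethyl 2-methylpropanedioate (dimethyl methylmalonate) | COC(=O)C(C)C(=O)OC | starting material
4 | dimethyl 2-methyl-2-[(1R)-3-oxocyclohept-4-en-1-yl]propanedioate | COC(=O)C(C)(C(=O)OC)[C@H]1CC(=O)C=CCC1 | intermediate
5 | methyl 2-[(1R)-3-oxocyclohept-4-en-1-yl]propanoate, both C11 epimers | COC(=O)C(C)[C@H]1CC(=O)C=CCC1 | intermediate
6 | methyl 2-[(1R)-3-(trifluoromethylsulfonyloxy)cyclohepta-2,4-dien-1-yl]propanoate, both C11 epimers | COC(=O)C(C)[C@H]1C=C(OS(=O)(=O)C(F)(F)F)C=CCC1 | intermediate
7 | methyl 2-[(1R)-cyclohepta-2,4-dien-1-yl]propanoate, both C11 epimers | COC(=O)C(C)[C@H]1C=CC=CCC1 | intermediate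
8 | endoperoxide: cyclohept-6-ene with a 1β,5β-epidioxy bridge and the 4α-[1-(methoxycarbonyl)ethyl] arm | O1[C@@H]2CC[C@@H](C(C)C(=O)OC)[C@H](O1)C=C2 | intermediate
9 | cis-diol: cyclohept-6-ene with 1β-OH, 5β-OH and the 4α-[1-(methoxycarbonyl)ethyl] arm | O[C@@H]1CC[C@@H](C(C)C(=O)OC)[C@H](O)C=C1 | intermediate
10 | 1-O-tert-butyldimethylsilyl ether of 9 (5β-OH free) | CC(C)(C)[Si](C)(C)O[C@@H]1CC[C@@H](C(C)C(=O)OC)[C@H](O)C=C1 | intermediate
11 | enone: cyclohept-6-en-5-one with 1β-OTBS and the 4α-[1-(methoxycarbonyl)ethyl] arm | CC(C)(C)[Si](C)(C)O[C@@H]1CC[C@@H](C(C)C(=O)OC)C(=O)C=C1 | intermediate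
12 | vinylmagnesium bromide | C=C[Mg]Br | starting material
13 | acetaldehyde | CC=O | starting material
14 | aldol: cycloheptan-5-one with 1β-OTBS, 4α ester arm, 6β-[(1R)-1-hydroxyethyl] and 7α-vinyl | CC(C)(C)[Si](C)(C)O[C@@H]1CC[C@@H](C(C)C(=O)OC)C(=O)[C@H]([C@@H](C)O)[C@H]1C=C | intermediate
15 | diol: as 14 with 5α-OH in place of the ketone | CC(C)(C)[Si](C)(C)O[C@@H]1CC[C@@H](C(C)C(=O)OC)[C@@H](O)[C@H]([C@@H](C)O)[C@H]1C=C | intermediate
16 | cis-fused γ-lactone (O5–C12, 4α,5α), (11S)-methyl, 1β-OTBS, 6β-[(1R)-1-hydroxyethyl], 7α-vinyl | CC(C)(C)[Si](C)(C)O[C@@H]1CC[C@H]2[C@H](C)C(=O)O[C@H]2[C@H]([C@@H](C)O)[C@H]1C=C | intermediate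
17 | 10-O-triethylsilyl ether of 16 | CC(C)(C)[Si](C)(C)O[C@@H]1CC[C@H]2[C@H](C)C(=O)O[C@H]2[C@H]([C@@H](C)O[Si](CC)(CC)CC)[C@H]1C=C | intermediate
18 | methyl ketone: as 17 with 7α-acetyl in place of vinyl | CC(C)(C)[Si](C)(C)O[C@@H]1CC[C@H]2[C@H](C)C(=O)O[C@H]2[C@H]([C@@H](C)O[Si](CC)(CC)CC)[C@H]1C(C)=O | intermediate
19 | trifluoroacetyl ketone: as 18 with 7α-(4,4,4-trifluoro-3-oxobutanoyl) | CC(C)(C)[Si](C)(C)O[C@@H]1CC[C@H]2[C@H](C)C(=O)O[C@H]2[C@H]([C@@H](C)O[Si](CC)(CC)CC)[C@H]1C(=O)CC(=O)C(F)(F)F | intermediate
20 | α-diazo ketone: as 18 with 7α-diazoacetyl | CC(C)(C)[Si](C)(C)O[C@@H]1CC[C@H]2[C@H](C)C(=O)O[C@H]2[C@H]([C@@H](C)O[Si](CC)(CC)CC)[C@H]1C(=O)C=[N+]=[N-] | intermediate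
21 | trans-fused cyclopentanone (6α-H, 7β-H): C8 ketone, 10β-CH3, 10α-OSiEt3, 1β-OTBS, lactone as in 16 | CC(C)(C)[Si](C)(C)O[C@@H]1CC[C@H]2[C@H](C)C(=O)O[C@H]2[C@H]3[C@H]1C(=O)C[C@]3(C)O[Si](CC)(CC)CC | intermediate
22 | C8–C9 enol triflate of 21 | CC(C)(C)[Si](C)(C)O[C@@H]1CC[C@H]2[C@H](C)C(=O)O[C@H]2[C@H]3[C@H]1C(OS(=O)(=O)C(F)(F)F)=C[C@]3(C)O[Si](CC)(CC)CC | intermediate
23 | cyclopentene: C8=C9, 10β-CH3, 10α-OSiEt3, 1β-OTBS, lactone | CC(C)(C)[Si](C)(C)O[C@@H]1CC[C@H]2[C@H](C)C(=O)O[C@H]2[C@H]3[C@H]1C=C[C@]3(C)O[Si](CC)(CC)CC | intermediate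
24 | 1β,10α-diol lactone | O[C@@H]1CC[C@H]2[C@H](C)C(=O)O[C@H]2[C@H]3[C@H]1C=C[C@]3(C)O | intermediate
25 | C1 ketone, 10α-hydroxy lactone | O=C1CC[C@H]2[C@H](C)C(=O)O[C@H]2[C@H]3[C@H]1C=C[C@]3(C)O | intermediate
26 | 1-methylene, 10α-hydroxy lactone | C=C1CC[C@H]2[C@H](C)C(=O)O[C@H]2[C@H]3[C@H]1C=C[C@]3(C)O | intermediate
27 | lactol of 26 (C12 hemiacetal, both anomers) | C=C1CC[C@H]2[C@H](C)C(O)O[C@H]2[C@H]3[C@H]1C=C[C@]3(C)O | intermediate
28 | triol: 5α-OH, 10α-OH, (11S,12S)-side chain CH(CH3)–CH(OH)–CH2–CH=CH2, 1-methylene | C=C1CC[C@@H]([C@H](C)[C@H](CC=C)O)[C@@H](O)[C@H]2[C@H]1C=C[C@]2(C)O | intermediate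
29 | 12-acetate of 28 | C=C1CC[C@@H]([C@H](C)[C@H](CC=C)OC(C)=O)[C@@H](O)[C@H]2[C@H]1C=C[C@]2(C)O | intermediate
30 | 2β-hydroxy derivative of 29 | C=C1[C@H](O)C[C@@H]([C@H](C)[C@H](CC=C)OC(C)=O)[C@@H](O)[C@H]2[C@H]1C=C[C@]2(C)O | intermediate
31 | 2-methyl-2-butene | CC=C(C)C | starting material
32 | CNP0126182.2 | C=C1[C@H](O)C[C@@H]([C@H](C)[C@H](CC=C(C)C)OC(C)=O)[C@@H](O)[C@H]2[C@H]1C=C[C@]2(C)O | target

**Count and risks**

Total step count: 25. Longest linear sequence: 25 steps (1 → 32); compounds 3, 12, 13 and 31 are bought.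

Steps most likely to fail:

1. Step 15 (key step). The carbenoid may be diverted: attack on the C1 silyl ether oxygen to form an oxonium ylide, insertion into the C2 methylene, or carbene dimerisation, instead of insertion at C10–H. Fallback (Wittig ring closure, oxygen delivered last), from 20: aqueous HBr in ether turns the diazo ketone into the bromomethyl ketone and cleaves the triethylsilyl ether to give bromo ketol F1. Dess–Martin oxidation gives bromo diketone F2. PPh3 gives phosphonium bromide F3, whose ylide (K2CO3, then PhMe at reflux) closes the ring by intramolecular Wittig reaction onto the C10 ketone, making the same C9–C10 connection as the double bond of cyclopentenone F4. Nucleophilic epoxidation (t-BuOOH, DBU) from the α face, anti to C5, gives epoxy ketone F5. Wharton transposition (N2H4·H2O, AcOH, MeOH) gives allylic alcohol F6 with the 10α hydroxyl and the C8=C9 alkene. Bu4NF then removes the silyl group and the route is rejoined at 24.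

2. Step 9. The titanium aldol may lose its syn selectivity, so that C10 forms with the wrong configuration (step 15 would carry this through by retention), or the aldol may revert. Fallback, from 11: the same conjugate addition, with the enolate transmetallated by ZnCl2 before acetaldehyde is added, should give anti aldol F7 through a closed chair transition state. Narasaka–Prasad reduction (Et2BOMe, NaBH4, THF/MeOH, −78 °C) places the C5 hydroxyl α, syn to the C10 hydroxyl, in diol F8. DBU closes epimeric lactone F9. Mitsunobu inversion at C10 (4-nitrobenzoic acid, PPh3, diisopropyl azodicarboxylate) gives nitrobenzoate F10, and methanolysis (K2CO3, MeOH) rejoins the route at 16.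

3. Step 24. The selenium ene reaction may show poor site selectivity (the doubly allylic C7–H against C2–H2), may attack the cyclopentene, or may over-oxidise to the enone. Fallback, from 25: kinetic enolisation toward C2 with LiN(SiMe3)2 (2.2 equiv, THF, −78 °C) and oxidation with 2-(phenylsulfonyl)-3-phenyloxaziridine from the β face give hydroxy ketone F11. Tebbe methylenation gives allylic alcohol F12. TESCl gives silyl ether F13. i-Bu2AlH gives lactol F14. (−)-Ipc2B(allyl) gives diol F15. Ac2O in pyridine gives acetate F16. HF·pyridine removes the silyl group and the route is rejoined at 30.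

Further compounds
F1 | step 15 | bromo ketol: 7α-bromoacetyl, 6β-[(1R)-1-hydroxyethyl], 1β-OTBS, lactone | CC(C)(C)[Si](C)(C)O[C@@H]1CC[C@H]2[C@H](C)C(=O)O[C@H]2[C@H]([C@@H](C)O)[C@H]1C(=O)CBr
F2 | step 15 | bromo diketone: 7α-bromoacetyl, 6β-acetyl | CC(C)(C)[Si](C)(C)O[C@@H]1CC[C@H]2[C@H](C)C(=O)O[C@H]2[C@H](C(C)=O)[C@H]1C(=O)CBr
F3 | step 15 | phosphonium bromide from F2 | CC(C)(C)[Si](C)(C)O[C@@H]1CC[C@H]2[C@H](C)C(=O)O[C@H]2[C@H](C(C)=O)[C@H]1C(=O)C[P+](c1ccccc1)(c1ccccc1)c1ccccc1.[Br-]
F4 | step 15 | trans-fused cyclopentenone: C8 ketone, C9=C10, 10-CH3 | CC(C)(C)[Si](C)(C)O[C@@H]1CC[C@H]2[C@H](C)C(=O)O[C@H]2[C@H]3[C@H]1C(=O)C=C3C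
F5 | step 15 | 9α,10α-epoxy ketone | CC(C)(C)[Si](C)(C)O[C@@H]1CC[C@H]2[C@H](C)C(=O)O[C@H]2[C@H]3[C@H]1C(=O)[C@@H]4O[C@]34C
F6 | step 15 | allylic alcohol: C8=C9, 10α-OH, 10β-CH3, 1β-OTBS, lactone | CC(C)(C)[Si](C)(C)O[C@@H]1CC[C@H]2[C@H](C)C(=O)O[C@H]2[C@H]3[C@H]1C=C[C@]3(C)O
F7 | step 9 | anti aldol: C10 epimer of 14, (10S) | CC(C)(C)[Si](C)(C)O[C@@H]1CC[C@@H](C(C)C(=O)OC)C(=O)[C@H]([C@H](C)O)[C@H]1C=C
F8 | step 9 | syn diol: 5α-OH, (10S) | CC(C)(C)[Si](C)(C)O[C@@H]1CC[C@@H](C(C)C(=O)OC)[C@@H](O)[C@H]([C@H](C)O)[C@H]1C=C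
F9 | step 9 | lactone epimeric with 16 at C10 | CC(C)(C)[Si](C)(C)O[C@@H]1CC[C@H]2[C@H](C)C(=O)O[C@H]2[C@H]([C@H](C)O)[C@H]1C=C
F10 | step 9 | 4-nitrobenzoate of 16, (10R) | CC(C)(C)[Si](C)(C)O[C@@H]1CC[C@H]2[C@H](C)C(=O)O[C@H]2[C@H]([C@@H](C)OC(=O)c3ccc(cc3)[N+](=O)[O-])[C@H]1C=C
F11 | step 24 | 2β-hydroxy C1 ketone lactone | O=C1[C@H](O)C[C@H]2[C@H](C)C(=O)O[C@H]2[C@H]3[C@H]1C=C[C@]3(C)O
F12 | step 24 | 2β-hydroxy 1-methylene lactone | C=C1[C@H](O)C[C@H]2[C@H](C)C(=O)O[C@H]2[C@H]3[C@H]1C=C[C@]3(C)O
F13 | step 24 | 2-O-triethylsilyl ether of F12 | C=C1[C@H](O[Si](CC)(CC)CC)C[C@H]2[C@H](C)C(=O)O[C@H]2[C@H]3[C@H]1C=C[C@]3(C)O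
F14 | step 24 | lactol of F13 | C=C1[C@H](O[Si](CC)(CC)CC)C[C@H]2[C@H](C)C(O)O[C@H]2[C@H]3[C@H]1C=C[C@]3(C)O
F15 | step 24 | allyl triol with 2-O-triethylsilyl, (12S) | C=C1[C@H](O[Si](CC)(CC)CC)C[C@@H]([C@H](C)[C@H](CC=C)O)[C@@H](O)[C@H]2[C@H]1C=C[C@]2(C)O
F16 | step 24 | 12-acetate of F15 | C=C1[C@H](O[Si](CC)(CC)CC)C[C@@H]([C@H](C)[C@H](CC=C)OC(C)=O)[C@@H](O)[C@H]2[C@H]1C=C[C@]2(C)O
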